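**Retrosynthetic overview**
1. The target comes from the fully protected flavanone by O-debenzylation, Boc removal, N-methylation and desilylation. All skeletal bonds are in place before these steps.
2. Ring A is made last and in one operation. It is the resorcinol ring whose piperidine-bearing C6 lies between the C5 and C7 oxygens and whose C4a–C8a edge is the enol-ether C=C of dihydropyranone ring C. A pyranone diazo ketone and a siloxyalkyne supply the bonds C8–C8a, C5–C6, C7–C8 and C4a–C5.
3. The diazo ketone comes from the pyranone-6-carboxylic acid, and this from an asymmetric hetero-Diels–Alder reaction of 4-(benzyloxy)benzaldehyde with the bis(silyl enol ether) of ethyl 2,4-dioxopentanoate (ring C, C2 set as S).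
4. The siloxyalkyne comes from a Kowalski ynolate of N-Boc-(R)-pipecolic ester (piperidine ring and C2′ from the chiral pool).
5. Ring order: piperidine and ring B are bought, ring C is formed by cycloaddition, ring A last by benzannulation.

Key step: step 7

Remark on the chemistry: the Si-face sense assumed for the (S)-BINOL/Ti(OiPr)4 catalyst in step 2 is the usual one for aryl aldehydes; if the carbinol centre came out R, (R)-BINOL would be used and nothing else changes.

**Route**

Step 1
Reactants: 1 ethyl 2,4-dioxopentanoate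
Product: 2 ethyl (2Z)-2,4-bis(trimethylsilyloxy)penta-2,4-dienoate
Conditions: Me3SiOTf (2.2 equiv), Et3N (2.5 equiv), Et2O, 0 °C to rt; filtered under argon, used crude
Reagents that add atoms: trimethylsilyl trifluoromethanesulfonate, C[Si](C)(C)OS(=O)(=O)C(F)(F)F
Why: Soft enolisation and O-silylation of both ketone carbonyls (silyl enol ether formation); C2=O can enolise only toward C3 and C4=O then only toward the methyl group, so the cross-conjugated 1,3-bis(silyloxy)diene is the only possible constitution.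

Step 2
Reactants: 2 ethyl (2Z)-2,4-bis(trimethylsilyloxy)penta-2,4-dienoate; 3 4-(benzyloxy)benzaldehyde
Product: 5 ethyl (S)-2-[4-(benzyloxy)phenyl]-4-oxo-3,4-dihydro-2H-pyran-6-carboxylate, via silyl aldol adduct 4 (not isolated)
Conditions: Ti(OiPr)4 (10 mol %), (S)-BINOL (20 mol %), 4 Å MS, Et2O, −20 °C to rt; then CF3CO2H, CH2Cl2, 0 °C, short contact
Reagents that add atoms: none
Why: Formal hetero-Diels–Alder reaction (Mukaiyama aldol then cyclocondensation) under chiral tetravalent-titanium/BINOL Lewis-acid catalysis: the CH2 terminus of 2 should add to the aldehyde on its Si face, which sets C2 as S, and acid then closes the δ-oxygen onto the α-keto-ester carbon with loss of silanol to give the 2,3-dihydro-4H-pyran-4-one.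

Step 3
Reactants: 5 ethyl (S)-2-[4-(benzyloxy)phenyl]-4-oxo-3,4-dihydro-2H-pyran-6-carboxylate
Product: 6 (S)-2-[4-(benzyloxy)phenyl]-4-oxo-3,4-dihydro-2H-pyran-6-carboxylic acid
Conditions: Me3SnOH (3 equiv), ClCH2CH2Cl, 70 °C; cold 0.5 M HCl work-up
Reagents that add atoms: trimethyltin hydroxide, C[Sn](C)(C)O
Why: Near-neutral tin-hydroxide ester hydrolysis of an activated (enol-ether-type 2-oxo acid) ester; aqueous alkali is avoided because deprotonation at C3 would open ring C by E1cB loss of the C2–O1 bond and erase the stereocentre.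

Step 4
Reactants: 6 (S)-2-[4-(benzyloxy)phenyl]-4-oxo-3,4-dihydro-2H-pyran-6-carboxylic acid
Product: 8 (S)-6-(2-diazoacetyl)-2-[4-(benzyloxy)phenyl]-2,3-dihydro-4H-pyran-4-one, via acid chloride 7 (not isolated)
Conditions: (COCl)2 (1.2 equiv), DMF (cat.), CH2Cl2, 0 °C to rt, evaporate; CH2N2 (2.5 equiv, Et2O), THF, −20 °C, 20 min, then N2 purge
Reagents that add atoms: oxalyl chloride, O=C(Cl)C(Cl)=O (chlorine of 7 only); diazomethane, C=[N+]=[N-]
Why: Acylation of diazomethane by the acid chloride (first stage of the Arndt–Eistert sequence, second equivalent removes HCl) should outrun 1,3-dipolar cycloaddition, because the C5=C6 bond is an alkoxy-substituted, trisubstituted enedione and so a slow dipolarophile at −20 °C with a small excess and short contact.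

Step 5
Reactants: 9 (R)-1-(tert-butoxycarbonyl)piperidine-2-carboxylic acid
Product: 10 1-tert-butyl 2-methyl (R)-piperidine-1,2-dicarboxylate
Conditions: MeI, K2CO3, DMF, rt
Reagents that add atoms: iodomethane, CI
Why: SN2 O-alkylation of the carboxylate under conditions too weakly basic to deprotonate the α-carbon, so the R configuration is kept.

Step 6
Reactants: 10 1-tert-butyl 2-methyl (R)-piperidine-1,2-dicarboxylate
Product: 12 tert-butyl (R)-2-{[(triisopropylsilyl)oxy]ethynyl}piperidine-1-carboxylate, via lithium ynolate 11 (not isolated)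
Conditions: CH2Br2, lithium 2,2,6,6-tetramethylpiperidide, THF, −78 °C (LiCHBr2 pre-formed), then 10; LiN(SiMe3)2; n-BuLi, −78 to 20 °C; iPr3SiCl, −78 to 0 °C; NaHCO3 work-up, Et3N-deactivated silica
Reagents that add atoms: dibromomethane, BrCBr (one carbon); chlorotriisopropylsilane, CC(C)[Si](Cl)(C(C)C)C(C)C
Why: Kowalski ynolate synthesis: LiCHBr2 adds to the ester, the derived dibromo ketone enolate undergoes Br/Li exchange and a carbenoid 1,2-shift of the piperidinyl carbon with retention, and the bulky silyl chloride traps the ynolate on oxygen; pre-forming LiCHBr2 keeps free amide base away from the ester α-CH so that C2′ stays R, and n-BuLi is held to one equivalent at low temperature to spare the Boc group.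

Step 7
Reactants: 8 (S)-6-(2-diazoacetyl)-2-[4-(benzyloxy)phenyl]-2,3-dihydro-4H-pyran-4-one; 12 tert-butyl (R)-2-{[(triisopropylsilyl)oxy]ethynyl}piperidine-1-carboxylate (1.3 equiv)
Product: 17 tert-butyl (R)-2-[(S)-2-(4-(benzyloxy)phenyl)-5-hydroxy-4-oxo-7-(triisopropylsilyloxy)chroman-6-yl]piperidine-1-carboxylate, via vinylketene 13 (not isolated), via vinylcyclobutenone 14 (not isolated), via dienylketene 15 (not isolated), via cyclohexadienone 16 (not isolated)
Conditions: hν (350–365 nm, Pyrex), degassed ClCH2CH2Cl (0.1 M), rt until 8 is consumed; then 80 °C in the dark, 3 h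
Reagents that add atoms: none
Why: Light expels N2 from 8 and the pyranone C6 (future C8a) migrates to the diazo carbon (photochemical Wolff rearrangement, bond C8–C8a) to give vinylketene 13, whose electrophilic carbonyl carbon bonds to the nucleophilic piperidine-bearing carbon of ynol silyl ether 12 while the siloxy carbon bonds to the former diazo carbon ([2+2], bonds C5–C6 and C7–C8), giving 4-vinylcyclobutenone 14. Ring strain drives reversible 4π electrocyclic opening of 14 to dienylketene 15, and ring A closes by thermal 6π disrotatory electrocyclisation of its E isomer (bond C4a–C5) to dienone 16, which enolises to the phenol; the warm period in the dark completes this relay. The closest known reaction type is the photochemical Danheiser benzannulation of α-diazo enones and of 2-furyl diazomethyl ketones (where the migrating carbon likewise carries the ring oxygen) with triisopropylsiloxyalkynes to resorcinol monosilyl ethers. No stereocentre is created: the sp3 carbons of 14 and 16 are transient, and C2 and C2′ are carried in from 8 and 12 and are not touched under these neutral conditions. The regioselectivity required, piperidinyl carbon between C5–OH and C7–OSi with hydrogen at C8, is secured by the ketene/ynol-ether polarity, and the ring holds the ketene trans to C4=O so that only closure at C4a is possible, the new C5–OH ending hydrogen-bonded to C4=O. Long-wavelength light addresses the diazo ketone chromophore and should spare the enone and the flavanone product, and the excess of 12 together with the chelated, flanked C5–OH should suppress ketene dimerisation and O-acylation of the product.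

Step 8
Reactants: 17 tert-butyl (R)-2-[(S)-2-(4-(benzyloxy)phenyl)-5-hydroxy-4-oxo-7-(triisopropylsilyloxy)chroman-6-yl]piperidine-1-carboxylate
Product: 18 tert-butyl (R)-2-[(S)-5-hydroxy-2-(4-hydroxyphenyl)-4-oxo-7-(triisopropylsilyloxy)chroman-6-yl]piperidine-1-carboxylate
Conditions: H2 (1 atm), 10% Pd/C, EtOAc, rt
Reagents that add atoms: none
Why: Catalytic hydrogenolysis of the aryl benzyl ether, done while nitrogen is still a carbamate so that the benzylic C2′–N bond is not at risk; the hydrogen-bonded aryl ketone and the silyl ether are inert under these conditions.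

Step 9
Reactants: 18 tert-butyl (R)-2-[(S)-5-hydroxy-2-(4-hydroxyphenyl)-4-oxo-7-(triisopropylsilyloxy)chroman-6-yl]piperidine-1-carboxylate
Product: 19 (S)-5-hydroxy-2-(4-hydroxyphenyl)-6-[(R)-piperidin-2-yl]-7-(triisopropylsilyloxy)chroman-4-one
Conditions: CF3CO2H/CH2Cl2 (1:4), 0 °C, 1 h; cold aq. NaHCO3 to pH 8, used at once
Reagents that add atoms: none
Why: Acidolysis of the Boc carbamate (loss of the tert-butyl cation, then decarboxylation); the hindered aryl silyl ether and the flavanone tolerate cold acid, and strong base is avoided in the work-up to keep C2 from epimerising by ring opening.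

Step 10
Reactants: 19 (S)-5-hydroxy-2-(4-hydroxyphenyl)-6-[(R)-piperidin-2-yl]-7-(triisopropylsilyloxy)chroman-4-one
Product: 20 (S)-5-hydroxy-2-(4-hydroxyphenyl)-6-[(R)-1-methylpiperidin-2-yl]-7-(triisopropylsilyloxy)chroman-4-one
Conditions: 37% aq. CH2O (1.5 equiv), NaBH(OAc)3 (2 equiv), AcOH (1 equiv), ClCH2CH2Cl, 0 °C to rt
Reagents that add atoms: formaldehyde, C=O
Why: Reductive amination (Borch-type) with a hydride too mild to reduce the chelated aryl ketone; the weakly acidic medium keeps the phenols protonated, and the C7 silyl ether tempers ring A toward competing Mannich attack at C8.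

Step 11
Reactants: 20 (S)-5-hydroxy-2-(4-hydroxyphenyl)-6-[(R)-1-methylpiperidin-2-yl]-7-(triisopropylsilyloxy)chroman-4-one
Product: 21 (S)-5,7-dihydroxy-2-(4-hydroxyphenyl)-6-[(R)-1-methylpiperidin-2-yl]chroman-4-one
Conditions: HF·pyridine, THF, 0 °C to rt; pH 7 phosphate buffer work-up
Reagents that add atoms: none
Why: Fluoride cleavage of the aryl silyl ether under acidic, non-basic conditions, which avoids the base-induced flavanone–chalcone equilibration that would epimerise C2.

**Compound list**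
1 | ethyl 2,4-dioxopentanoate | CCOC(=O)C(=O)CC(C)=O | starting material
2 | ethyl (2Z)-2,4-bis(trimethylsilyloxy)penta-2,4-dienoate | CCOC(=O)/C(O[Si](C)(C)C)=C/C(=C)O[Si](C)(C)C | intermediate
3 | 4-(benzyloxy)benzaldehyde | O=Cc1ccc(OCc2ccccc2)cc1 | starting material
4 | ethyl (2Z,6S)-6-[4-(benzyloxy)phenyl]-4-oxo-2,6-bis(trimethylsilyloxy)hex-2-enoate (silyl aldol adduct) | CCOC(=O)/C(O[Si](C)(C)C)=C/C(=O)C[C@H](O[Si](C)(C)C)c1ccc(OCc2ccccc2)cc1 | intermediate
5 | ethyl (S)-2-[4-(benzyloxy)phenyl]-4-oxo-3,4-dihydro-2H-pyran-6-carboxylate | CCOC(=O)C1=CC(=O)C[C@@H](c2ccc(OCc3ccccc3)cc2)O1 | intermediate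
6 | (S)-2-[4-(benzyloxy)phenyl]-4-oxo-3,4-dihydro-2H-pyran-6-carboxylic acid | OC(=O)C1=CC(=O)C[C@@H](c2ccc(OCc3ccccc3)cc2)O1 | intermediate
7 | (S)-2-[4-(benzyloxy)phenyl]-4-oxo-3,4-dihydro-2H-pyran-6-carbonyl chloride | ClC(=O)C1=CC(=O)C[C@@H](c2ccc(OCc3ccccc3)cc2)O1 | intermediate
8 | (S)-6-(2-diazoacetyl)-2-[4-(benzyloxy)phenyl]-2,3-dihydro-4H-pyran-4-one | [N-]=[N+]=CC(=O)C1=CC(=O)C[C@@H](c2ccc(OCc3ccccc3)cc2)O1 | intermediate
9 | (R)-1-(tert-butoxycarbonyl)piperidine-2-carboxylic acid | CC(C)(C)OC(=O)N1CCCC[C@@H]1C(=O)O | starting material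
10 | 1-tert-butyl 2-methyl (R)-piperidine-1,2-dicarboxylate | CC(C)(C)OC(=O)N1CCCC[C@@H]1C(=O)OC | intermediate
11 | lithium 2-[(R)-1-(tert-butoxycarbonyl)piperidin-2-yl]ethynolate | CC(C)(C)OC(=O)N1CCCC[C@@H]1C#C[O-].[Li+] | intermediate
12 | tert-butyl (R)-2-{[(triisopropylsilyl)oxy]ethynyl}piperidine-1-carboxylate | CC(C)(C)OC(=O)N1CCCC[C@@H]1C#CO[Si](C(C)C)(C(C)C)C(C)C | intermediate
13 | (S)-2-[4-(benzyloxy)phenyl]-6-(2-oxoethenyl)-2,3-dihydro-4H-pyran-4-one (vinylketene) | O=C=CC1=CC(=O)C[C@@H](c2ccc(OCc3ccccc3)cc2)O1 | intermediate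
14 | tert-butyl (2R)-2-{3-[(2S)-2-(4-(benzyloxy)phenyl)-4-oxo-3,4-dihydro-2H-pyran-6-yl]-4-oxo-2-(triisopropylsilyloxy)cyclobut-1-en-1-yl}piperidine-1-carboxylate (ring sp3 carbon as both epimers) | CC(C)(C)OC(=O)N1CCCC[C@@H]1C1=C(O[Si](C(C)C)(C(C)C)C(C)C)C(C2=CC(=O)C[C@@H](c3ccc(OCc4ccccc4)cc3)O2)C1=O | intermediate
15 | tert-butyl (2R)-2-{(2E)-3-[(2S)-2-(4-(benzyloxy)phenyl)-4-oxo-3,4-dihydro-2H-pyran-6-yl]-1-(oxomethylidene)-2-(triisopropylsilyloxy)prop-2-en-1-yl}piperidine-1-carboxylate (dienylketene) | CC(C)(C)OC(=O)N1CCCC[C@@H]1C(=C=O)\C(O[Si](C(C)C)(C(C)C)C(C)C)=C/C1=CC(=O)C[C@@H](c2ccc(OCc3ccccc3)cc2)O1 | intermediate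
16 | tert-butyl (2R)-2-[(2S)-2-(4-(benzyloxy)phenyl)-4,5-dioxo-7-(triisopropylsilyloxy)-3,4,4a,5-tetrahydro-2H-chromen-6-yl]piperidine-1-carboxylate (C4a as both epimers) | CC(C)(C)OC(=O)N1CCCC[C@@H]1C1=C(O[Si](C(C)C)(C(C)C)C(C)C)C=C2O[C@H](c3ccc(OCc4ccccc4)cc3)CC(=O)C2C1=O | intermediate
17 | tert-butyl (R)-2-[(S)-2-(4-(benzyloxy)phenyl)-5-hydroxy-4-oxo-7-(triisopropylsilyloxy)chroman-6-yl]piperidine-1-carboxylate | CC(C)(C)OC(=O)N1CCCC[C@@H]1c1c(O[Si](C(C)C)(C(C)C)C(C)C)cc2c(c1O)C(=O)C[C@@H](c1ccc(OCc3ccccc3)cc1)O2 | intermediate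
18 | tert-butyl (R)-2-[(S)-5-hydroxy-2-(4-hydroxyphenyl)-4-oxo-7-(triisopropylsilyloxy)chroman-6-yl]piperidine-1-carboxylate | CC(C)(C)OC(=O)N1CCCC[C@@H]1c1c(O[Si](C(C)C)(C(C)C)C(C)C)cc2c(c1O)C(=O)C[C@@H](c1ccc(O)cc1)O2 | intermediate
19 | (S)-5-hydroxy-2-(4-hydroxyphenyl)-6-[(R)-piperidin-2-yl]-7-(triisopropylsilyloxy)chroman-4-one | N1CCCC[C@@H]1c1c(O[Si](C(C)C)(C(C)C)C(C)C)cc2c(c1O)C(=O)C[C@@H](c1ccc(O)cc1)O2 | intermediate
20 | (S)-5-hydroxy-2-(4-hydroxyphenyl)-6-[(R)-1-methylpiperidin-2-yl]-7-(triisopropylsilyloxy)chroman-4-one | CN1CCCC[C@@H]1c1c(O[Si](C(C)C)(C(C)C)C(C)C)cc2c(c1O)C(=O)C[C@@H](c1ccc(O)cc1)O2 | intermediate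
21 | (S)-5,7-dihydroxy-2-(4-hydroxyphenyl)-6-[(R)-1-methylpiperidin-2-yl]chroman-4-one | CN1CCCC[C@@H]1c1c(O)cc2c(c1O)C(=O)C[C@@H](c1ccc(O)cc1)O2 | target

**Step count**
Total: 11 steps. Longest linear sequence: 9 steps (steps 1, 2, 3, 4, 7, 8, 9, 10, 11); steps 5 and 6 form the second branch.

**Steps most likely to fail**

Step 7. The vinylketene is generated slowly and at low concentration under light, while the hindered, α-branched siloxyalkyne may add sluggishly. Ketene dimerisation, photoreaction of the enone chromophore or over-irradiation of the product could then take over. Fallback (sets out from 8, comes back at 14, which is heated to 17 as in step 7): the ketene is made thermally by dehydrochlorination instead of by light. Wolff rearrangement of 8 in the dark with PhCO2Ag/Et3N in THF–H2O should give 2-[(S)-2-(4-(benzyloxy)phenyl)-4-oxo-3,4-dihydro-2H-pyran-6-yl]acetic acid F1, which is used at once because it is a vinylogous β-keto acid. (COCl)2 with catalytic DMF converts it into 2-[(S)-2-(4-(benzyloxy)phenyl)-4-oxo-3,4-dihydro-2H-pyran-6-yl]acetyl chloride F2. Slow addition of Et3N to F2 and 12 in CH2Cl2 at 0 °C to rt releases 13 at a chosen rate for the known ketene–siloxyalkyne [2+2] cycloaddition.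

Step 2. The ester-bearing dienol ether is less nucleophilic than the usual 1-alkoxy-3-siloxydienes and the aldehyde is electron-rich, so conversion or facial selectivity may be poor. Acid-induced ionisation at the benzylic carbinol during cyclisation could also erode the enantiomeric purity. Fallback (sets out from 3, comes back at 5): the carbinol centre is set by allylation and the ring is built stepwise. Keck allylation of 3 (allyltributylstannane, Ti(OiPr)4/(S)-BINOL, same facial model) should give (S)-1-[4-(benzyloxy)phenyl]but-3-en-1-ol F3. Wacker oxidation (PdCl2 cat., CuCl, O2, DMF–H2O) gives (S)-4-[4-(benzyloxy)phenyl]-4-hydroxybutan-2-one F4. Double deprotonation with LiN(SiMe3)2 (2.2 equiv, THF, −78 °C) and Claisen condensation with diethyl oxalate gives ethyl (S)-6-[4-(benzyloxy)phenyl]-6-hydroxy-2,4-dioxohexanoate F5. Brief treatment with CF3CO2H in CH2Cl2 at 0 °C cyclodehydrates it to 5.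

Step 4. Diazomethane may add as a 1,3-dipole across the C5=C6 enedione bond of 7 or 8 (pyrazoline formation) in competition with acylation. Fallback (sets out from 7, comes back at 8): diazo transfer replaces diazomethane. Stille ketone synthesis on 7 (Me4Sn, Pd(PPh3)4 cat., toluene, 60 °C) should give (S)-6-acetyl-2-[4-(benzyloxy)phenyl]-2,3-dihydro-4H-pyran-4-one F6. Kinetic deprotonation of the acetyl methyl group with LiN(SiMe3)2 (THF, −78 °C) and trapping with CF3CO2CH2CF3 gives 1-[(S)-2-(4-(benzyloxy)phenyl)-4-oxo-3,4-dihydro-2H-pyran-6-yl]-4,4,4-trifluorobutane-1,3-dione F7. Detrifluoroacetylative diazo transfer (MeSO2N3, Et3N, H2O, MeCN, rt) then delivers 8.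

**Further compounds**
F1 | step 7 | 2-[(S)-2-(4-(benzyloxy)phenyl)-4-oxo-3,4-dihydro-2H-pyran-6-yl]acetic acid | OC(=O)CC1=CC(=O)C[C@@H](c2ccc(OCc3ccccc3)cc2)O1
F2 | step 7 | 2-[(S)-2-(4-(benzyloxy)phenyl)-4-oxo-3,4-dihydro-2H-pyran-6-yl]acetyl chloride | ClC(=O)CC1=CC(=O)C[C@@H](c2ccc(OCc3ccccc3)cc2)O1
F3 | step 2 | (S)-1-[4-(benzyloxy)phenyl]but-3-en-1-ol | C=CC[C@H](O)c1ccc(OCc2ccccc2)cc1
F4 | step 2 | (S)-4-[4-(benzyloxy)phenyl]-4-hydroxybutan-2-one | CC(=O)C[C@H](O)c1ccc(OCc2ccccc2)cc1
F5 | step 2 | ethyl (S)-6-[4-(benzyloxy)phenyl]-6-hydroxy-2,4-dioxohexanoate | CCOC(=O)C(=O)CC(=O)C[C@H](O)c1ccc(OCc2ccccc2)cc1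
F6 | step 4 | (S)-6-acetyl-2-[4-(benzyloxy)phenyl]-2,3-dihydro-4H-pyran-4-one | CC(=O)C1=CC(=O)C[C@@H](c2ccc(OCc3ccccc3)cc2)O1
F7 | step 4 | 1-[(S)-2-(4-(benzyloxy)phenyl)-4-oxo-3,4-dihydro-2H-pyran-6-yl]-4,4,4-trifluorobutane-1,3-dione | O=C(CC(=O)C(F)(F)F)C1=CC(=O)C[C@@H](c2ccc(OCc3ccccc3)cc2)O1
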